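**Plan**

1. Germacrane numbering is used. Ring A is C1–C10 (C14 on C10, C15 on C4). Ring B is the γ-lactone O–C12–C11–C7–C6 (C13 on C11). The side chain is C1′–C4′. TBS = tert-butyldimethylsilyl.
2. Bonds cut, in retrosynthetic order: both O–Si bonds; C1=C10 (ring-closing metathesis); O–C6 together with C11–C12 (CO2 leaves and the two ends are joined as a C6–C11 bond); the C8–O acyl bond; C8–C9; C6–C11/C7–C11 (ethylidene transfer); C5–C6; C3–C4.
3. Enabling feature: in ring B the O–C12(=O) unit is one CO2 molecule spanning C6 and C11. These two carbons stand 1,3 across C7, and C6 is allylic to C4=C5. Ring B is therefore the CO2 adduct of a C6–C7–C11 vinylcyclopropane, a temporary ring that the target does not contain.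
4. Forward order: open chain, then the temporary cyclopropane, then ring B by CO2 insertion, then ring A.
5. Stereochemistry: C4=C5 comes from a chelate-controlled anti-carbomagnesiation. C6, C7 and C11 come from one dioxaborolane-controlled cyclopropanation and are relayed through the insertion. C8 comes from the Ipc2B reagent and C3′ from (R)-3-bromo-2-methylpropan-1-ol. The Z geometry of C1=C10 comes from ring strain in the metathesis.

Key step: step 10

Assumption: the SMILES is read literally. C1=C10 is Z (C2 and C9 cis). C4=C5 has C3 and C6 trans (Z by CIP because of CH2OH). The centres are 6R,7R,8S,11S,3′S.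

**Step 1**
Reactants: 1 prop-2-yn-1-ol; 2 but-3-en-1-ylmagnesium bromide
Product: 4 (Z)-2-(but-3-en-1-yl)-3-iodoprop-2-en-1-ol, via alkenylmagnesium alkoxide chelate 3 (not isolated)
Conditions: 2 (2.5 equiv), CuI (10 mol %), THF, −10 °C to rt; then I2, −78 to 0 °C; aq. NH4Cl
Reagents that add atoms: iodine, II
Why: Copper-catalysed anti-carbomagnesiation of propargyl alcohol puts the butenyl group on the inner carbon and holds magnesium cis to the alkoxide in a five-membered chelate, so iodinolysis with retention should place iodine cis to CH2OH and trans to the C3 chain.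

**Step 2**
Reactants: 4 (Z)-2-(but-3-en-1-yl)-3-iodoprop-2-en-1-ol
Product: 5 (Z)-tert-butyl{[2-(iodomethylidene)hex-5-en-1-yl]oxy}dimethylsilane
Conditions: TBSCl, imidazole, CH2Cl2, 0 °C to rt
Reagents that add atoms: tert-butyldimethylsilyl chloride, CC(C)(C)[Si](C)(C)Cl
Why: Standard silylation of a primary allylic alcohol, which leaves the olefin geometry untouched.

**Step 3**
Reactants: 5 (Z)-tert-butyl{[2-(iodomethylidene)hex-5-en-1-yl]oxy}dimethylsilane; 6 (E)-3-(tributylstannyl)prop-2-en-1-ol
Product: 7 (2E,4Z)-5-[(TBSO)methyl]nona-2,4,8-trien-1-ol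
Conditions: PdCl2(MeCN)2 (5 mol %), DMF, rt
Reagents that add atoms: none
Why: Stille coupling of an alkenyl iodide and an alkenylstannane forms C5–C6 with retention of both olefin geometries and tolerates the free alcohol.

**Step 4**
Reactants: 7 (2E,4Z)-5-[(TBSO)methyl]nona-2,4,8-trien-1-ol
Product: 8 [(1S,2R,3R)-2-{(1Z)-2-[(TBSO)methyl]hexa-1,5-dien-1-yl}-3-methylcyclopropyl]methanol
Conditions: Et2Zn, CH3CHI2, (4R,5R)-2-butyl-N,N,N′,N′-tetramethyl-1,3,2-dioxaborolane-4,5-dicarboxamide (1.2 equiv), CH2Cl2, −40 to 0 °C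
Reagents that add atoms: 1,1-diiodoethane, CC(I)I
Why: In this Charette-type asymmetric Simmons–Smith cyclopropanation the zinc alkoxide delivers the ethylidene carbenoid only to the allylic-alcohol olefin C6=C7, the E olefin gives C5/C8 trans, the (4R,5R)-dioxaborolane selects the face in the sense known for E-allylic alcohols, and the methyl group is placed anti to CH2OH.

**Step 5**
Reactants: 8 [(1S,2R,3R)-2-{(1Z)-2-[(TBSO)methyl]hexa-1,5-dien-1-yl}-3-methylcyclopropyl]methanol
Product: 9 (1S,2R,3R)-2-{(1Z)-2-[(TBSO)methyl]hexa-1,5-dien-1-yl}-3-methylcyclopropane-1-carbaldehyde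
Conditions: Dess–Martin periodinane, pyridine, CH2Cl2, 0 °C to rt
Reagents that add atoms: none
Why: Dess–Martin oxidation is neutral enough for the vinylcyclopropane, and the trans arrangement of formyl and alkenyl groups excludes the retro-Claisen ring opening of cis isomers.

**Step 6**
Reactants: 9 (1S,2R,3R)-2-{(1Z)-2-[(TBSO)methyl]hexa-1,5-dien-1-yl}-3-methylcyclopropane-1-carbaldehyde
Product: 11 (1S)-1-[(1S,2R,3R)-2-{(1Z)-2-[(TBSO)methyl]hexa-1,5-dien-1-yl}-3-methylcyclopropyl]-3-methylbut-3-en-1-ol, via diisopinocampheylborinate 10 (not isolated)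
Conditions: (−)-Ipc2BOMe, 2-methylallylmagnesium chloride, Et2O, 0 °C to rt; then 9, −78 °C; NaOH, H2O2
Reagents that add atoms: 2-methylallylmagnesium chloride, C=C(C)C[Mg]Cl
Why: Brown methallylation through a closed chair transition state is reagent-controlled, and the borane derived from (+)-α-pinene gives the S carbinol with α-branched aldehydes, which sets C8.

**Step 7**
Reactants: 12 (R)-3-bromo-2-methylpropan-1-ol
Product: 13 (R)-(3-bromo-2-methylpropoxy)(tert-butyl)dimethylsilane
Conditions: TBSCl, imidazole, CH2Cl2, 0 °C to rt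
Reagents that add atoms: tert-butyldimethylsilyl chloride, CC(C)(C)[Si](C)(C)Cl
Why: Routine silylation of a primary alcohol that does not touch the stereocentre.

**Step 8**
Reactants: 13 (R)-(3-bromo-2-methylpropoxy)(tert-butyl)dimethylsilane
Product: 15 (S)-4-(TBSO)-3-methylbutanoic acid, via Grignard reagent 14 (not isolated)
Conditions: Mg, THF, reflux; then CO2, −20 °C; aq. citric acid
Reagents that add atoms: carbon dioxide, O=C=O
Why: Carboxylation of a primary Grignard reagent adds C1′, and the stereocentre is β to magnesium and keeps its spatial arrangement (the descriptor changes from R to S only through CIP priorities).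

**Step 9**
Reactants: 11 (1S)-1-[(1S,2R,3R)-2-{(1Z)-2-[(TBSO)methyl]hexa-1,5-dien-1-yl}-3-methylcyclopropyl]-3-methylbut-3-en-1-ol; 15 (S)-4-(TBSO)-3-methylbutanoic acid
Product: 16 (1S)-1-[(1S,2R,3R)-2-{(1Z)-2-[(TBSO)methyl]hexa-1,5-dien-1-yl}-3-methylcyclopropyl]-3-methylbut-3-en-1-yl (3S)-4-(TBSO)-3-methylbutanoate
Conditions: DCC, DMAP (cat.), CH2Cl2, 0 °C to rt
Reagents that add atoms: none
Why: Steglich esterification acylates at oxygen under neutral conditions, so the acid-labile cyclopropylcarbinyl centre C8 keeps its configuration.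

**Step 10**
Reactants: 16 (1S)-1-[(1S,2R,3R)-2-{(1Z)-2-[(TBSO)methyl]hexa-1,5-dien-1-yl}-3-methylcyclopropyl]-3-methylbut-3-en-1-yl (3S)-4-(TBSO)-3-methylbutanoate
Product: 19 (1S)-1-[(2R,3R,4S)-2-{(1Z)-2-[(TBSO)methyl]hexa-1,5-dien-1-yl}-4-methyl-5-oxooxolan-3-yl]-3-methylbut-3-en-1-yl (3S)-4-(TBSO)-3-methylbutanoate, via allyl alkyl nickelacycle 17 (not isolated), via nickel carboxylate 18 (not isolated)
Conditions: Ni(cod)2 (10 mol %), IPr = 1,3-bis(2,6-diisopropylphenyl)imidazol-2-ylidene (12 mol %), CO2 (30 bar), toluene, 50 °C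
Reagents that add atoms: carbon dioxide, O=C=O
Why: Proposed new method: zerovalent nickel bound to C4=C5 should insert into the strained allylic C6–C11 bond, an elementary step known from the nickel–carbene-catalysed vinylcyclopropane-to-cyclopentene rearrangement and the nickel-catalysed silaborative opening of unactivated vinylcyclopropanes, to give the σ-alkyl π-allyl complex of divalent nickel 17, whose nucleophilic Ni–C11 bond inserts CO2 to give carboxylate 18, whose oxygen then closes on the allyl terminus C6 and releases zerovalent nickel. The closest known reaction types are the palladium-catalysed formal [3+2] cycloadditions of CO2 to methylenecyclopropanes, trimethylenemethane precursors and vinyl epoxides, and the lactone-forming telomerisation of butadiene and CO2. The only ring closed is the γ-lactone, by 5-exo attack of oxygen on C6 instead of seven-membered closure on the fully substituted C4. C7 is untouched; C11 keeps its configuration because insertion into C–C and insertion of CO2 into Ni–C both go with retention, and it could in any case be epimerised by base to the wanted all-trans lactone; C6 is set trans to the C8 arm because syn/anti equilibration of the allyl unit and reversible C–O closure funnel into the trans,trans-lactone. The step needs cleavage of C6–C11 and not C6–C7, which the branched ester-bearing C8 substituent on C7 against the small methyl on C11 should secure, and it needs CO2 capture to outrun β-hydride loss from C13 and reductive elimination to the cyclopentene, hence a bulky carbene ligand that leaves no free cis site, a moderate temperature and a high CO2 pressure. The two remote terminal olefins bind nickel only reversibly, and the strain of the three-membered ring pays for the fixation of CO2.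

**Step 11**
Reactants: 19 (1S)-1-[(2R,3R,4S)-2-{(1Z)-2-[(TBSO)methyl]hexa-1,5-dien-1-yl}-4-methyl-5-oxooxolan-3-yl]-3-methylbut-3-en-1-yl (3S)-4-(TBSO)-3-methylbutanoate
Product: 20 15,4′-bis-O-TBS ether of the target
Conditions: second-generation Hoveyda–Grubbs catalyst (10 mol %), 1,4-benzoquinone (20 mol %), toluene (0.5 mM), 90 °C, argon sparge
Reagents that add atoms: none
Why: Ring-closing metathesis starts at the monosubstituted olefin and closes on the 1,1-disubstituted one, the hindered C4=C5 stays out, and a ten-membered ring that already holds one trans olefin accepts the new trisubstituted olefin in the less strained Z form, as is usual for ten-membered germacranolide rings closed in this way.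

**Step 12**
Reactants: 20 15,4′-bis-O-TBS ether of the target
Product: 21 target, (3S,3aR,4S,6Z,10Z,11aR)-10-(hydroxymethyl)-3,6-dimethyl-2-oxo-2,3,3a,4,5,8,9,11a-octahydrocyclodeca[b]furan-4-yl (3S)-4-hydroxy-3-methylbutanoate
Conditions: HF·pyridine, excess pyridine, THF, 0 °C
Reagents that add atoms: none
Why: Buffered fluoride cleaves both primary silyl ethers under conditions too mild for transannular cyclisation of the diene or for lactonisation of the freed γ-hydroxy ester.

**Compound list**

1 | prop-2-yn-1-ol | C#CCO | starting material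
2 | but-3-en-1-ylmagnesium bromide | C=CCC[Mg]Br | starting material
3 | alkenylmagnesium alkoxide chelate (Mg bound to C5 and to O15) | C=CCCC1=C[Mg]OC1 | intermediate
4 | (Z)-2-(but-3-en-1-yl)-3-iodoprop-2-en-1-ol | C=CCC/C(CO)=C/I | intermediate
5 | (Z)-tert-butyl{[2-(iodomethylidene)hex-5-en-1-yl]oxy}dimethylsilane | C=CCC/C(CO[Si](C)(C)C(C)(C)C)=C/I | intermediate
6 | (E)-3-(tributylstannyl)prop-2-en-1-ol | CCCC[Sn](CCCC)(CCCC)/C=C/CO | starting material
7 | (2E,4Z)-5-[(TBSO)methyl]nona-2,4,8-trien-1-ol | C=CCC/C(CO[Si](C)(C)C(C)(C)C)=C/C=C/CO | intermediate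
8 | [(1S,2R,3R)-2-{(1Z)-2-[(TBSO)methyl]hexa-1,5-dien-1-yl}-3-methylcyclopropyl]methanol | C=CCC/C(CO[Si](C)(C)C(C)(C)C)=C/[C@H]1[C@@H](C)[C@@H]1CO | intermediate
9 | (1S,2R,3R)-cyclopropane-1-carbaldehyde corresponding to 8 | C=CCC/C(CO[Si](C)(C)C(C)(C)C)=C/[C@H]1[C@@H](C)[C@@H]1C=O | intermediate
10 | diisopinocampheylborinate of 11 | C=CCC/C(CO[Si](C)(C)C(C)(C)C)=C/[C@H]1[C@@H](C)[C@@H]1[C@@H](OB([C@@H]2C[C@@H]3C[C@@H](C3(C)C)[C@H]2C)[C@@H]2C[C@@H]3C[C@@H](C3(C)C)[C@H]2C)CC(C)=C | intermediate
11 | (1S)-1-[(1S,2R,3R)-cyclopropyl]-3-methylbut-3-en-1-ol (8S carbinol) | C=CCC/C(CO[Si](C)(C)C(C)(C)C)=C/[C@H]1[C@@H](C)[C@@H]1[C@@H](O)CC(C)=C | intermediate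
12 | (R)-3-bromo-2-methylpropan-1-ol | BrC[C@H](C)CO | starting material
13 | (R)-(3-bromo-2-methylpropoxy)(tert-butyl)dimethylsilane | BrC[C@H](C)CO[Si](C)(C)C(C)(C)C | intermediate
14 | Grignard reagent of 13 | Br[Mg]C[C@H](C)CO[Si](C)(C)C(C)(C)C | intermediate
15 | (S)-4-(TBSO)-3-methylbutanoic acid | OC(=O)C[C@H](C)CO[Si](C)(C)C(C)(C)C | intermediate
16 | vinylcyclopropane ester (11 acylated by 15) | C=CCC/C(CO[Si](C)(C)C(C)(C)C)=C/[C@H]1[C@@H](C)[C@@H]1[C@@H](OC(=O)C[C@H](C)CO[Si](C)(C)C(C)(C)C)CC(C)=C | intermediate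
17 | allyl alkyl nickelacycle, IPr-ligated, drawn in the σ form with Ni on C6 and C11 | C=CCC/C(CO[Si](C)(C)C(C)(C)C)=C/[C@H]1[Ni](=C2N(c3c(C(C)C)cccc3C(C)C)C=CN2c2c(C(C)C)cccc2C(C)C)[C@@H](C)[C@@H]1[C@@H](OC(=O)C[C@H](C)CO[Si](C)(C)C(C)(C)C)CC(C)=C | intermediate
18 | nickel carboxylate, IPr-ligated, drawn in the σ form with Ni on C6 and O | C=CCC/C(CO[Si](C)(C)C(C)(C)C)=C/[C@H]1[Ni](=C2N(c3c(C(C)C)cccc3C(C)C)C=CN2c2c(C(C)C)cccc2C(C)C)OC(=O)[C@@H](C)[C@@H]1[C@@H](OC(=O)C[C@H](C)CO[Si](C)(C)C(C)(C)C)CC(C)=C | intermediate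
19 | all-trans γ-lactone diene (6R,7R,8S,11S,3′S) | C=CCC/C(CO[Si](C)(C)C(C)(C)C)=C/[C@H]1OC(=O)[C@@H](C)[C@@H]1[C@@H](OC(=O)C[C@H](C)CO[Si](C)(C)C(C)(C)C)CC(C)=C | intermediate
20 | 15,4′-bis-O-TBS ether of the target | C/C1=C/CC/C(CO[Si](C)(C)C(C)(C)C)=C/[C@H]2OC(=O)[C@@H](C)[C@@H]2[C@@H](OC(=O)C[C@H](C)CO[Si](C)(C)C(C)(C)C)C1 | intermediate
21 | CNP0160815.1 | C/C1=C/CC/C(CO)=C/[C@H]2OC(=O)[C@@H](C)[C@@H]2[C@@H](OC(=O)C[C@H](C)CO)C1 | target

**Step count**

Total step count: 12. Longest linear sequence: 10 (steps 1–6 and 9–12).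

**Steps most likely to fail**

Step 10. The hindered trisubstituted olefin may bind nickel too weakly for ring opening. The nickelacycle may lose a β-hydrogen or collapse to the cyclopentene before CO2 is taken up. CO2 may be attacked by the allyl end instead of C11.

The fallback sets out from 5 and returns at 19.
- Iodine–lithium exchange on 5 (n-BuLi, Et2O, −78 °C) and DMF give (Z)-3-[(TBSO)methyl]hepta-2,6-dienal F1.
- (S)-4-Benzyloxazolidin-2-one is N-acylated with methyl 4-chloro-4-oxobutanoate to give the succinyl imide F2.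
- The dibutylboron enolate of F2 (Bu2BOTf, Et3N) adds to F1 in an Evans syn-aldol reaction, and the aldolate closes on the methyl ester to give the trans-lactone imide F3.
- LiOH/H2O2 gives the lactone acid F4.
- The dianion of F4 (NaHMDS) is methylated with MeI anti to the C7 substituent to give the α-methyl lactone acid F5.
- BH3·SMe2 gives the hydroxymethyl lactone F6.
- Dess–Martin oxidation gives the formyl lactone F7.
- The methallylborane of step 6 gives the homoallylic alcohol F8.
- Steglich esterification of F8 by 15 gives 19.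

Step 11. Oligomerisation may outrun closure of the strained ring, or the catalyst may decay on the 1,1-disubstituted olefin.

The fallback sets out from 19 and returns at 20.
- Lemieux–Johnson cleavage (OsO4 cat., NaIO4, 2,6-lutidine, dioxane–water) should cut the two terminal olefins. The hindered C4=C5, which is deactivated by two allylic C–O bonds, should survive. The product is the keto aldehyde F9.
- Intramolecular McMurry coupling under slow addition (TiCl3(DME)1.5, Zn–Cu couple, DME, reflux) forms C1=C10.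

Step 4. Site selectivity among four olefins may be poor, or the placement of the methyl group may be poorly controlled. An error at C11 alone is harmless, because base corrects it after step 10.

The fallback sets out from 5 and returns at 8.
- Commercial (E)-3-(4,4,5,5-tetramethyl-1,3,2-dioxaborolan-2-yl)prop-2-en-1-ol, which has a single olefin, is cyclopropanated under the conditions of step 4 to give the borylcyclopropylmethanol F10.
- Suzuki–Miyaura coupling of F10 and 5 (PdCl2(dppf), Cs2CO3, THF–water, 65 °C) forms C5–C6 with retention at the cyclopropyl carbon.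

**Further compounds**

F1 | step 10 | (Z)-3-[(TBSO)methyl]hepta-2,6-dienal | C=CCC/C(CO[Si](C)(C)C(C)(C)C)=C/C=O
F2 | step 10 | methyl 4-[(S)-4-benzyl-2-oxooxazolidin-3-yl]-4-oxobutanoate | COC(=O)CCC(=O)N1[C@@H](Cc2ccccc2)COC1=O
F3 | step 10 | (S)-4-benzyl-3-[(2R,3S)-2-alkenyl-5-oxooxolane-3-carbonyl]oxazolidin-2-one (alkenyl as in 19) | C=CCC/C(CO[Si](C)(C)C(C)(C)C)=C/[C@H]1OC(=O)C[C@@H]1C(=O)N1[C@@H](Cc2ccccc2)COC1=O
F4 | step 10 | (2R,3S)-2-alkenyl-5-oxooxolane-3-carboxylic acid | C=CCC/C(CO[Si](C)(C)C(C)(C)C)=C/[C@H]1OC(=O)C[C@@H]1C(=O)O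
F5 | step 10 | (2R,3S,4S)-2-alkenyl-4-methyl-5-oxooxolane-3-carboxylic acid | C=CCC/C(CO[Si](C)(C)C(C)(C)C)=C/[C@H]1OC(=O)[C@@H](C)[C@@H]1C(=O)O
F6 | step 10 | (3S,4R,5R)-5-alkenyl-4-(hydroxymethyl)-3-methyloxolan-2-one | C=CCC/C(CO[Si](C)(C)C(C)(C)C)=C/[C@H]1OC(=O)[C@@H](C)[C@@H]1CO
F7 | step 10 | (2R,3S,4S)-2-alkenyl-4-methyl-5-oxooxolane-3-carbaldehyde | C=CCC/C(CO[Si](C)(C)C(C)(C)C)=C/[C@H]1OC(=O)[C@@H](C)[C@@H]1C=O
F8 | step 10 | (3S,4R,5R)-5-alkenyl-4-[(1S)-1-hydroxy-3-methylbut-3-en-1-yl]-3-methyloxolan-2-one | C=CCC/C(CO[Si](C)(C)C(C)(C)C)=C/[C@H]1OC(=O)[C@@H](C)[C@@H]1[C@@H](O)CC(C)=C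
F9 | step 11 | keto aldehyde (C1 formyl, C10 methyl ketone) derived from 19 | O=CCC/C(CO[Si](C)(C)C(C)(C)C)=C/[C@H]1OC(=O)[C@@H](C)[C@@H]1[C@@H](OC(=O)C[C@H](C)CO[Si](C)(C)C(C)(C)C)CC(C)=O
F10 | step 4 | [(1R,2R,3S)-2-methyl-3-(4,4,5,5-tetramethyl-1,3,2-dioxaborolan-2-yl)cyclopropyl]methanol | CC1(C)OB(OC1(C)C)[C@H]1[C@@H](C)[C@@H]1CO
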